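The target is cut first at the O–C1' ether bond, giving 4-hydroxy-5-methylcoumarin and an (R)-acetoxy C10 dienol, and then at C4a–C5. Ring A (C4a, C5, C6, C7, C8, C8a) carries only the C5 methyl and shares C4a=C8a with lactone ring B. It therefore unfolds to a penta-1,3-dienyl chain on C6 of a 4-methoxy-2-pyranone, whose bond-localised C5=C6 olefin completes a hexatriene. In one photochemical operation the chain isomerises, a six-electron electrocyclisation forms C4a–C5, and iodine aromatises the dihydro ring to 4-methoxy-5-methylcoumarin. The precursor is 4-methoxy-6-[(1E,3E)-penta-1,3-dienyl]-2-pyranone, two steps from commercial materials.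

Key step: step 3

Assumption: 4-methoxy-6-methyl-2H-pyran-2-one, crotonaldehyde, (tert-butyldimethylsilyloxy)acetaldehyde, 2-(triphenylphosphoranylidene)propanal and (+)-B-allyldiisopinocampheylborane (pentane solution) are taken as commercial.

Locants: primed numbers count the dienyl chain from the pyranone in steps 1–3, and the C10 chain from the ether oxygen in steps 5–10.

Design remarks:
- **Chain attachment.** Crotonaldehyde is sensitive to hot alkoxide, so the chain is attached by a low-temperature lithium dienolate aldol followed by a separate dehydration.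
- **Oxidant.** An acyclic diene irradiated under O2 is exposed to photooxygenation, and free HI would attack the enol ether. Iodine is therefore used stoichiometrically under argon with an epoxide as acid trap.
- **Prenyl terminus.** Prenyl-metal reagents add to aldehydes through their γ-carbon and would give the branched carbinol. The linear prenyl terminus is instead made by asymmetric allylation followed by cross-metathesis.

Step 1
Reactants: 1 4-methoxy-6-methyl-2H-pyran-2-one; 2 (E)-but-2-enal (crotonaldehyde)
Product: 4 rac-6-[(3E)-2-hydroxypent-3-en-1-yl]-4-methoxy-2H-pyran-2-one, via lithium dienolate 3 (not isolated)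
Conditions: LiN(SiMe3)2, THF, −78 °C; then 2, −78 °C; AcOH quench
Reagents that add atoms: none
Why: Vinylogous aldol addition, in which the hindered amide base removes a proton from the C6 methyl group (charge delocalised through the ring to the lactone carbonyl) and the lithium dienolate adds 1,2 to the enal at low temperature; the new carbinol centre is racemic and is erased in step 2.

Step 2
Reactants: 4 rac-6-[(3E)-2-hydroxypent-3-en-1-yl]-4-methoxy-2H-pyran-2-one
Product: 6 4-methoxy-6-[(1E,3E)-penta-1,3-dien-1-yl]-2H-pyran-2-one, via allylic mesylate 5 (not isolated)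
Conditions: MsCl, Et3N, CH2Cl2, 0 °C; then DBU, 0 °C to rt
Reagents that add atoms: none
Why: Mesylation followed by E1cB-type elimination, in which only the acidic C1' methylene next to the pyranone offers a removable hydrogen, so the new olefin forms in conjugation and should adopt the more stable E geometry.

Step 3
Reactants: 6 4-methoxy-6-[(1E,3E)-penta-1,3-dien-1-yl]-2H-pyran-2-one
Product: 9 4-methoxy-5-methyl-2H-chromen-2-one, via (1Z,3E)-dienylpyranone 7 (not isolated), via trans-4a,5-dihydrocoumarin 8 (not isolated)
Conditions: hν (365 nm), I2 (1.1 equiv), propylene oxide (excess), degassed toluene (ca. 1 mM, argon, flow coil), rt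
Reagents that add atoms: none
Why: Proposed new method: light absorbed by the pyranone–diene chromophore of 6 scrambles the chain olefins, and the 1'Z isomer 7, in its doubly s-cis conformer, brings the methyl-bearing C4' within reach of pyranone C5. A conrotatory six-electron electrocyclisation of the C5=C6–C1'=C2'–C3'=C4' triene then forms the C4a–C5 bond and closes the six-membered carbocycle (ring A) as dihydrocoumarin 8, after which iodine atoms abstract H-4a and H-5 and propylene oxide binds the HI, so that aromatisation makes the sequence irreversible. The closest known reaction type is the Mallory oxidative photocyclisation of stilbenes and of styryl or dienyl arenes and heteroarenes in its iodine–epoxide variant; a 2-pyranone C5=C6 bond has not yet served as the triene terminus. The two stereocentres of 8 (C4a and C5, trans by orbital symmetry from the 3'E olefin) are transient and vanish on aromatisation, so neither the chain geometry of 6 nor facial selectivity matters. Regioselectivity is secured by connectivity, because C5 is the only carbon neighbour of C6 inside the ring and closure there puts the methyl on C5, peri to the methoxy group. Chemoselectivity against [2+2] dimerisation, four-electron closure of the pyranone and photooxygenation of the diene is sought through millimolar dilution, 365 nm light that only the extended chromophore of 6 and 7 (not 9) absorbs, and exclusion of O2.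

Step 4
Reactants: 9 4-methoxy-5-methyl-2H-chromen-2-one
Product: 10 4-hydroxy-5-methyl-2H-chromen-2-one
Conditions: HBr (33% in AcOH), 90 °C
Reagents that add atoms: none
Why: Acidic ether cleavage of a vinylogous methyl ester, in which protonation of the lactone carbonyl makes the coumarin oxygen a good leaving group and bromide attacks the unhindered methyl carbon by SN2, so the peri C5 methyl cannot slow the reaction.

Step 5
Reactants: 11 [(tert-butyldimethylsilyl)oxy]acetaldehyde; 12 2-(triphenyl-λ5-phosphanylidene)propanal
Product: 13 (2E)-4-[(tert-butyldimethylsilyl)oxy]-2-methylbut-2-enal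
Conditions: toluene, 80 °C
Reagents that add atoms: none
Why: Wittig olefination with a stabilised formyl ylide, which should give the E-trisubstituted enal, while the α-branched conjugated product aldehyde is too unreactive to be homologated a second time.

Step 6
Reactants: 13 (2E)-4-[(tert-butyldimethylsilyl)oxy]-2-methylbut-2-enal
Product: 15 (2E,4R)-1-[(tert-butyldimethylsilyl)oxy]-3-methylhepta-2,6-dien-4-ol, via diisopinocampheylborinate 14 (not isolated)
Conditions: (+)-Ipc2B(allyl), Et2O, −78 °C; then NaOH, 30% H2O2, 0 °C to rt
Reagents that add atoms: (+)-B-allyldiisopinocampheylborane (enantiomer derived from (−)-α-pinene), C=CCB([C@H]1C[C@H]2C[C@@H]([C@@H]1C)C2(C)C)[C@H]1C[C@H]2C[C@@H]([C@@H]1C)C2(C)C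
Why: Brown asymmetric allylboration through a closed Zimmerman–Traxler chair, in which the isopinocampheyl groups of this reagent enantiomer steer the allyl group to the Re face of the aldehyde and thereby set C4' as R, the oxidative work-up then freeing the alcohol.

Step 7
Reactants: 15 (2E,4R)-1-[(tert-butyldimethylsilyl)oxy]-3-methylhepta-2,6-dien-4-ol
Product: 16 (2E,4R)-1-[(tert-butyldimethylsilyl)oxy]-3-methylhepta-2,6-dien-4-yl acetate
Conditions: Ac2O, Et3N, 4-(dimethylamino)pyridine (cat.), CH2Cl2, 0 °C to rt
Reagents that add atoms: acetic anhydride, CC(=O)OC(C)=O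
Why: Nucleophile-catalysed O-acylation (Steglich-type acetylation) takes place at oxygen only, so the C4'–O bond and its R configuration are retained.

Step 8
Reactants: 16 (2E,4R)-1-[(tert-butyldimethylsilyl)oxy]-3-methylhepta-2,6-dien-4-yl acetate
Product: 17 (2E,4R)-1-[(tert-butyldimethylsilyl)oxy]-3,7-dimethylocta-2,6-dien-4-yl acetate
Conditions: 2-methylbut-2-ene (large excess), second-generation Grubbs catalyst (H2IMes)(PCy3)Cl2Ru=CHPh (5 mol %), CH2Cl2, 40 °C
Reagents that add atoms: 2-methylbut-2-ene, CC=C(C)C
Why: Olefin cross-metathesis, in which the monosubstituted terminal alkene is the only olefin of 16 that engages the ruthenium carbene readily, the excess partner delivers the isopropylidene cap, propene escapes, and the hindered trisubstituted C2'=C3' olefin and the stereocentre stay untouched.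

Step 9
Reactants: 17 (2E,4R)-1-[(tert-butyldimethylsilyl)oxy]-3,7-dimethylocta-2,6-dien-4-yl acetate
Product: 18 (2E,4R)-1-hydroxy-3,7-dimethylocta-2,6-dien-4-yl acetate
Conditions: HF·pyridine, pyridine, THF, 0 °C to rt
Reagents that add atoms: none
Why: Fluoride-driven desilylation under buffered conditions that are neither basic enough to cleave the acetate nor acidic enough to ionise the allylic C4'–O bond, and the E olefin keeps the two oxygens too far apart for acyl migration.

Step 10
Reactants: 10 4-hydroxy-5-methyl-2H-chromen-2-one; 18 (2E,4R)-1-hydroxy-3,7-dimethylocta-2,6-dien-4-yl acetate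
Product: 19 (2E,4R)-3,7-dimethyl-1-[(5-methyl-2-oxo-2H-chromen-4-yl)oxy]octa-2,6-dien-4-yl acetate (target)
Conditions: PPh3, DIAD, THF, 0 °C to rt
Reagents that add atoms: none
Why: Mitsunobu etherification, in which the acidic vinylogous carboxylic acid 10 protonates the phosphine–azodicarboxylate adduct and its O4 oxyanion displaces the primary allylic oxyphosphonium group at C1' by SN2, leaving the remote C4' stereocentre and the E olefin unchanged.

Compound list

1 | 4-methoxy-6-methyl-2H-pyran-2-one | COc1cc(C)oc(=O)c1 | starting material
2 | (E)-but-2-enal (crotonaldehyde) | C/C=C/C=O | starting material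
3 | lithium 4-methoxy-6-methylidene-6H-pyran-2-olate (lithium dienolate of 1) | [Li+].[O-]C1=CC(OC)=CC(=C)O1 | intermediate (not isolated)
4 | rac-6-[(3E)-2-hydroxypent-3-en-1-yl]-4-methoxy-2H-pyran-2-one | COc1cc(CC(O)/C=C/C)oc(=O)c1 | intermediate
5 | rac-(3E)-1-(4-methoxy-2-oxo-2H-pyran-6-yl)pent-3-en-2-yl methanesulfonate | COc1cc(CC(OS(C)(=O)=O)/C=C/C)oc(=O)c1 | intermediate (not isolated)
6 | 4-methoxy-6-[(1E,3E)-penta-1,3-dien-1-yl]-2H-pyran-2-one | COc1cc(=O)oc(/C=C/C=C/C)c1 | intermediate
7 | 4-methoxy-6-[(1Z,3E)-penta-1,3-dien-1-yl]-2H-pyran-2-one | COc1cc(=O)oc(/C=C\C=C\C)c1 | intermediate (not isolated)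
8 | rac-(4aS,5S)-4-methoxy-5-methyl-4a,5-dihydro-2H-chromen-2-one (H-4a and H-5 trans; one enantiomer drawn) | COC1=CC(=O)OC2=CC=C[C@H](C)[C@@H]12 | intermediate (not isolated)
9 | 4-methoxy-5-methyl-2H-chromen-2-one | COc1cc(=O)oc2cccc(C)c12 | intermediate
10 | 4-hydroxy-5-methyl-2H-chromen-2-one | Cc1cccc2oc(=O)cc(O)c12 | intermediate
11 | [(tert-butyldimethylsilyl)oxy]acetaldehyde | CC(C)(C)[Si](C)(C)OCC=O | starting material
12 | 2-(triphenyl-λ5-phosphanylidene)propanal | CC(C=O)=P(c1ccccc1)(c1ccccc1)c1ccccc1 | starting material
13 | (2E)-4-[(tert-butyldimethylsilyl)oxy]-2-methylbut-2-enal | CC(C)(C)[Si](C)(C)OC/C=C(\C)C=O | intermediate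
14 | (2E,4R)-1-[(tert-butyldimethylsilyl)oxy]-3-methylhepta-2,6-dien-4-yl diisopinocampheylborinate | C=CC[C@@H](OB([C@H]1C[C@H]2C[C@@H]([C@@H]1C)C2(C)C)[C@H]1C[C@H]2C[C@@H]([C@@H]1C)C2(C)C)/C(C)=C/CO[Si](C)(C)C(C)(C)C | intermediate (not isolated)
15 | (2E,4R)-1-[(tert-butyldimethylsilyl)oxy]-3-methylhepta-2,6-dien-4-ol | C=CC[C@@H](O)/C(C)=C/CO[Si](C)(C)C(C)(C)C | intermediate
16 | (2E,4R)-1-[(tert-butyldimethylsilyl)oxy]-3-methylhepta-2,6-dien-4-yl acetate | C=CC[C@@H](OC(C)=O)/C(C)=C/CO[Si](C)(C)C(C)(C)C | intermediate
17 | (2E,4R)-1-[(tert-butyldimethylsilyl)oxy]-3,7-dimethylocta-2,6-dien-4-yl acetate | CC(C)=CC[C@@H](OC(C)=O)/C(C)=C/CO[Si](C)(C)C(C)(C)C | intermediate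
18 | (2E,4R)-1-hydroxy-3,7-dimethylocta-2,6-dien-4-yl acetate | CC(C)=CC[C@@H](OC(C)=O)/C(C)=C/CO | intermediate
19 | (2E,4R)-3,7-dimethyl-1-[(5-methyl-2-oxo-2H-chromen-4-yl)oxy]octa-2,6-dien-4-yl acetate | CC(=O)O[C@H](CC=C(C)C)/C(C)=C/COc1cc(=O)oc2cccc(C)c12 | target

Total step count: 10. Longest linear sequence: 6 steps (steps 5–10). The coumarin branch contributes 5 steps (steps 1–4 and step 10).

Steps most likely to fail

1. **Step 3 (the labelled step).**
   - Risk: the excited state may relax by E/Z isomerisation alone. Bimolecular [2+2] photoaddition or four-electron closure of the pyranone may outrun the six-electron closure. Iodine may also degrade the diene. A hydrogen shift at the dihydro stage would be harmless, since DDQ treatment of the crude photolysate should complete the aromatisation.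
   - Fallback (known chemistry; ring A is made first and lactone ring B is closed last): it sets out from crotonaldehyde 2 and comes back to the route at 10, bypassing steps 1–4. Michael addition of ethyl acetoacetate to 2, followed by intramolecular aldol condensation (NaOEt cat., EtOH, then acid), should give ethyl 6-methyl-2-oxocyclohex-3-ene-1-carboxylate F1. Bromination–dehydrobromination (Br2, AcOH, 0 °C to reflux) aromatises it to ethyl 2-hydroxy-6-methylbenzoate F2. Acetylation (Ac2O, pyridine) gives ethyl 2-acetoxy-6-methylbenzoate F3. An intramolecular Claisen (Dieckmann-type) condensation of the acetate enolate onto the benzoate (NaH, THF) then closes ring B to 10.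

2. **Step 10.**
   - Risk: the ambident coumarin anion may react through the lactone carbonyl oxygen or through C3 instead of O4, a drift that the peri C5 methyl could aggravate. Allylic transposition during displacement is a lesser concern.
   - Fallback: it sets out from 18 and comes back at 19. Appel bromination (CBr4, PPh3, CH2Cl2, 0 °C) should give (2E,4R)-1-bromo-3,7-dimethylocta-2,6-dien-4-yl acetate F4. F4 alkylates the preformed cesium salt of 10 (Cs2CO3, DMF, 0 °C to rt) by direct halide displacement. The dissociated, hard oxyanion in a dipolar aprotic solvent favours O- over C-alkylation.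

3. **Step 1.**
   - Risk: ring metalation at C3 may compete with deprotonation of the methyl group. The dienolate may add in conjugate fashion, or it may simply take a γ-proton from the enal.
   - Fallback: it sets out from 1 and comes back at 6, replacing steps 1 and 2 by an olefination. Wohl–Ziegler bromination (NBS, azobisisobutyronitrile, PhCF3, reflux) should give 6-(bromomethyl)-4-methoxy-2H-pyran-2-one F5. A Michaelis–Arbuzov reaction (P(OEt)3, 120 °C) gives diethyl [(4-methoxy-2-oxo-2H-pyran-6-yl)methyl]phosphonate F6. Horner–Wadsworth–Emmons olefination with 2 (NaH, THF, 0 °C) then delivers 6 directly.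

Further compounds

F1 | step 3 | ethyl 6-methyl-2-oxocyclohex-3-ene-1-carboxylate (racemic, mixture of diastereomers) | CCOC(=O)C1C(C)CC=CC1=O
F2 | step 3 | ethyl 2-hydroxy-6-methylbenzoate | CCOC(=O)c1c(C)cccc1O
F3 | step 3 | ethyl 2-acetoxy-6-methylbenzoate | CCOC(=O)c1c(C)cccc1OC(C)=O
F4 | step 10 | (2E,4R)-1-bromo-3,7-dimethylocta-2,6-dien-4-yl acetate | CC(C)=CC[C@@H](OC(C)=O)/C(C)=C/CBr
F5 | step 1 | 6-(bromomethyl)-4-methoxy-2H-pyran-2-one | COc1cc(CBr)oc(=O)c1
F6 | step 1 | diethyl [(4-methoxy-2-oxo-2H-pyran-6-yl)methyl]phosphonate | CCOP(=O)(Cc1cc(OC)cc(=O)o1)OCC
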